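Ring B (the bromocyclohexanol; C1 carbinol, C2 bromide, C4 side-chain carbon) is disconnected across C2–C3 and C4–C5 to an alkyl vinyl ketone that already carries the complete epoxycyclohexane ring A, made from (S)-carvone, and to (Z)-1-bromo-2-silyloxybutadiene. The key step, a catalyst-controlled endo Diels–Alder reaction, exploits the 1,3-cis relationship of the C2 bromine and the C4 side chain and the para relationship of C4 and C1: in one operation it closes ring B, sets C2 and C4 and leaves C1 as a ketone. The dienophile carbonyl later becomes the exocyclic methylene; equatorial methyl addition to C1 completes the cis-bromohydrin.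

Key step: step 10

Remark: the enantiomer of the phosphoramide catalyst that gives the drawn ring-B configuration is chosen by trial.

Step 1
Reactants: 1 (S)-(+)-carvone
Product: 3 ethyl 2-[(1R,6S)-3-methyl-2-oxo-6-(prop-1-en-2-yl)cyclohex-3-en-1-yl]acetate, via lithium dienolate 2 (not isolated)
Conditions: LDA (commercial solution), THF, −78 °C; BrCH2CO2Et, −78 → −20 °C
Reagents that add atoms: ethyl bromoacetate, BrCC(=O)OCC
Why: Kinetic alpha'-deprotonation gives the cross-conjugated dienolate and enolate alkylation occurs anti to the neighbouring isopropenyl group, which sets the new ring stereocenter trans to it (also the thermodynamically favoured epimer).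

Step 2
Reactants: 3 keto ester
Product: 4 N-tosylhydrazone of 3
Conditions: TsNHNH2, EtOH, cat. AcOH, 50 °C
Reagents that add atoms: 4-methylbenzenesulfonohydrazide, Cc1ccc(cc1)S(=O)(=O)NN
Why: Hydrazone formation by condensation of the enone carbonyl with tosylhydrazide; no stereocenter changes because the alpha center is already in its stable trans arrangement.

Step 3
Reactants: 4 tosylhydrazone
Product: 6 ethyl 2-[(1S,6S)-3-methyl-6-(prop-1-en-2-yl)cyclohex-2-en-1-yl]acetate, via allylic diazene 5 (not isolated)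
Conditions: catecholborane, CHCl3, 0 °C; NaOAc·3H2O, reflux
Reagents that add atoms: none
Why: Kabalka reduction, in which 1,2-hydride delivery to the unsaturated tosylhydrazone, loss of sulfinate and retro-ene extrusion of N2 from the allylic diazene move the double bond onto the former carbonyl carbon, giving the 1-methylcyclohexene with the ester arm on its allylic carbon; no stereocenter is formed.

Step 4
Reactants: 6 alkene ester
Product: 7 2-[(1S,6S)-3-methyl-6-(prop-1-en-2-yl)cyclohex-2-en-1-yl]ethan-1-ol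
Conditions: LiAlH4, Et2O, 0 °C
Reagents that add atoms: none
Why: Hydride reduction of the ester to the primary alcohol; the isolated alkenes and both stereocenters are inert to LiAlH4.

Step 5
Reactants: 7 bishomoallylic alcohol
Product: 8 2-[(1R,2R,3S,6S)-6-methyl-3-(prop-1-en-2-yl)-7-oxabicyclo[4.1.0]heptan-2-yl]ethan-1-ol
Conditions: VO(acac)2 (cat.), t-BuOOH, CH2Cl2, 0 °C → rt
Reagents that add atoms: tert-butyl hydroperoxide, CC(C)(C)OO
Why: Hydroxyl-directed epoxidation, in which the vanadium alkoxide of the bishomoallylic alcohol delivers the peroxide oxygen to the face of the ring alkene that carries the hydroxyethyl arm, setting both oxirane carbons cis to that arm and trans to the isopropenyl group, while the 1,1-disubstituted alkene is out of reach and less electron-rich.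

Step 6
Reactants: 8 epoxy alcohol
Product: 9 2-[(1R,2R,3S,6S)-6-methyl-3-(prop-1-en-2-yl)-7-oxabicyclo[4.1.0]heptan-2-yl]acetaldehyde
Conditions: Dess–Martin periodinane, NaHCO3, CH2Cl2, 0 °C → rt
Reagents that add atoms: none
Why: Dess–Martin oxidation of the primary alcohol to the aldehyde under buffered, non-acidic conditions that spare the oxirane; the aldehyde has no alpha stereocenter.

Step 7
Reactants: 9 epoxy aldehyde
Product: 10 1-[(1R,2R,3S,6S)-6-methyl-3-(prop-1-en-2-yl)-7-oxabicyclo[4.1.0]heptan-2-yl]but-3-en-2-ol (both carbinol epimers)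
Conditions: CH2=CHMgBr, THF, −78 °C; sat. aq NH4Cl
Reagents that add atoms: vinylmagnesium bromide, C=C[Mg]Br
Why: Grignard 1,2-addition to the aldehyde at low temperature; the carbinol center forms as both epimers, which does not matter because it is oxidised next, and the alkoxide cannot open the oxirane because the arm sits on the same face as the epoxide oxygen.

Step 8
Reactants: 10 allylic alcohol
Product: 11 1-[(1R,2R,3S,6S)-6-methyl-3-(prop-1-en-2-yl)-7-oxabicyclo[4.1.0]heptan-2-yl]but-3-en-2-one
Conditions: Dess–Martin periodinane, NaHCO3, CH2Cl2, 0 °C; used promptly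
Reagents that add atoms: none
Why: Dess–Martin oxidation of the allylic alcohol to the vinyl ketone removes the carbinol stereocenter and gives the dienophile; the buffered, neutral medium avoids conjugate addition and oxirane opening.

Step 9
Reactants: 12 1,4-dibromobutan-2-one
Product: 14 (Z)-1-bromo-2-(triisopropylsilyloxy)buta-1,3-diene, via 1-bromobut-3-en-2-one 13 (not isolated)
Conditions: iPr2NEt, CH2Cl2, −78 → −20 °C; then iPr2NEt, TIPSOTf, −78 → 0 °C
Reagents that add atoms: triisopropylsilyl trifluoromethanesulfonate, CC(C)[Si](OS(=O)(=O)C(F)(F)F)(C(C)C)C(C)C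
Why: E1cB loss of HBr from the beta-bromo ketone gives bromomethyl vinyl ketone, whose only enolisable position is then silylated by soft enolisation to the 2-silyloxy diene; the Z enol ether (bromine cis to oxygen, trans to the vinyl group) is the expected geometry and the only one that can reach the s-cis diene conformation.

Step 10
Reactants: 11 epoxy vinyl ketone; 14 bromo silyloxy diene
Product: 16 (2R,4R)-2-bromo-4-{2-[(1R,2R,3S,6S)-6-methyl-3-(prop-1-en-2-yl)-7-oxabicyclo[4.1.0]heptan-2-yl]acetyl}cyclohexan-1-one, via silyl enol ether cycloadduct 15 (not isolated)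
Conditions: 3,3'-bis(2,4,6-triisopropylphenyl)-BINOL N-triflyl phosphoramide (10 mol%, enantiomer that gives 16), toluene, −78 → −40 °C; then Bu4NF, AcOH, THF, −40 → 0 °C
Reagents that add atoms: none
Why: The chiral N-triflyl phosphoramide protonates or hydrogen-bonds the s-cis enone carbonyl of 11 and lowers its LUMO, so that diene 14 adds in a concerted, asynchronous [4+2] in which the nucleophilic CHBr terminus bonds to the enone beta-carbon and the CH2 terminus to the alpha-carbon; the closest known reaction type is the N-triflyl phosphoramide-catalysed Diels–Alder reaction of alkyl vinyl ketones with 1-substituted 2-silyloxy-1,3-dienes. Ring B is closed by this intermolecular [4+2] cycloaddition, which forms the C2–C3 and C4–C5 bonds suprafacially on both partners. C4 is set by the catalyst, which exposes the Re face of the enone alpha-carbon, and C2 follows from the endo transition state combined with the Z geometry of the bromo enol ether (bromine outside), which places Br and the acyl group cis. The step needs para regioselectivity (secured by the 2-silyloxy donor), endo selectivity (secured by the acid-bound carbonyl), catalyst control of the face (the ring-A stereocenters are too remote to compete) and survival of the oxirane, which is helped by the low temperature, the non-polar solvent and its hindered, cis-flanked position. Buffered fluoride then cleaves the silyl enol ether with protonation at C6, which creates no stereocenter and leaves the alpha-bromo ketone configurationally intact.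

Step 11
Reactants: 16 bromo diketone
Product: 17 1-[(1R,3R,4S)-3-bromo-4-hydroxy-4-methylcyclohexyl]-2-[(1R,2R,3S,6S)-6-methyl-3-(prop-1-en-2-yl)-7-oxabicyclo[4.1.0]heptan-2-yl]ethan-1-one
Conditions: MeTi(OiPr)3 (from ClTi(OiPr)3 and MeLi, Et2O, −40 °C), −20 °C → rt; aq work-up
Reagents that add atoms: methyltitanium triisopropoxide, C[Ti](OC(C)C)(OC(C)C)OC(C)C (its methyl group comes from methyllithium, [Li]C)
Why: Chemoselective carbonyl addition of the non-basic methyltitanium reagent to the activated, less hindered alpha-bromo cyclohexanone in preference to the alpha-branched side-chain ketone; equatorial attack, trans to the equatorial bromine, sets C1 with axial OH cis to Br (the usual cis-halohydrin outcome of organometallic addition to 2-halocyclohexanones), and the oxirane and the alkyl bromide are inert to this reagent.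

Step 12
Reactants: 17 bromohydrin ketone
Product: 18 (1S,2R,4R)-2-bromo-1-methyl-4-{3-[(1R,2R,3S,6S)-6-methyl-3-(prop-1-en-2-yl)-7-oxabicyclo[4.1.0]heptan-2-yl]prop-1-en-2-yl}cyclohexan-1-ol (CNP0213097.1)
Conditions: Cp2TiMe2 (excess), toluene, 65 °C, dark
Reagents that add atoms: dimethyltitanocene, [CH3-].[CH3-].[Ti+4].c1cc[cH-]c1.c1cc[cH-]c1
Why: Petasis methylenation, in which the titanocene methylidene formed on heating converts the hindered, enolisable ketone to the 1,1-disubstituted alkene through an oxatitanacyclobutane without base, so the bromohydrin, the oxirane and the adjacent C4 stereocenter (already in its equatorial, thermodynamically preferred configuration) are kept; excess reagent covers the free tertiary alcohol.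

Compound list
1 | (S)-(+)-carvone, (5S)-2-methyl-5-(prop-1-en-2-yl)cyclohex-2-en-1-one | CC1=CC[C@@H](CC1=O)C(C)=C | starting material
2 | lithium (3S)-6-methyl-3-(prop-1-en-2-yl)cyclohexa-1,5-dien-1-olate (kinetic dienolate of 1) | CC1=CC[C@@H](C=C1[O-])C(C)=C.[Li+] | intermediate
3 | ethyl 2-[(1R,6S)-3-methyl-2-oxo-6-(prop-1-en-2-yl)cyclohex-3-en-1-yl]acetate | CCOC(=O)C[C@@H]1[C@@H](C(=C)C)CC=C(C)C1=O | intermediate
4 | ethyl 2-[(1R,6S)-3-methyl-6-(prop-1-en-2-yl)-2-(2-tosylhydrazinylidene)cyclohex-3-en-1-yl]acetate | CCOC(=O)C[C@@H]1[C@@H](C(=C)C)CC=C(C)C1=NNS(=O)(=O)c1ccc(C)cc1 | intermediate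
5 | ethyl 2-[(1R,6S)-2-diazenyl-3-methyl-6-(prop-1-en-2-yl)cyclohex-3-en-1-yl]acetate (both epimers at the diazenyl carbon) | CCOC(=O)C[C@@H]1[C@@H](C(=C)C)CC=C(C)C1N=N | intermediate
6 | ethyl 2-[(1S,6S)-3-methyl-6-(prop-1-en-2-yl)cyclohex-2-en-1-yl]acetate | CCOC(=O)C[C@@H]1[C@@H](C(=C)C)CCC(C)=C1 | intermediate
7 | 2-[(1S,6S)-3-methyl-6-(prop-1-en-2-yl)cyclohex-2-en-1-yl]ethan-1-ol | OCC[C@@H]1[C@@H](C(=C)C)CCC(C)=C1 | intermediate
8 | 2-[(1R,2R,3S,6S)-6-methyl-3-(prop-1-en-2-yl)-7-oxabicyclo[4.1.0]heptan-2-yl]ethan-1-ol | OCC[C@@H]1[C@@H](C(=C)C)CC[C@]2(C)O[C@H]12 | intermediate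
9 | 2-[(1R,2R,3S,6S)-6-methyl-3-(prop-1-en-2-yl)-7-oxabicyclo[4.1.0]heptan-2-yl]acetaldehyde | O=CC[C@@H]1[C@@H](C(=C)C)CC[C@]2(C)O[C@H]12 | intermediate
10 | 1-[(1R,2R,3S,6S)-6-methyl-3-(prop-1-en-2-yl)-7-oxabicyclo[4.1.0]heptan-2-yl]but-3-en-2-ol (both carbinol epimers) | C=CC(O)C[C@@H]1[C@@H](C(=C)C)CC[C@]2(C)O[C@H]12 | intermediate
11 | 1-[(1R,2R,3S,6S)-6-methyl-3-(prop-1-en-2-yl)-7-oxabicyclo[4.1.0]heptan-2-yl]but-3-en-2-one | C=CC(=O)C[C@@H]1[C@@H](C(=C)C)CC[C@]2(C)O[C@H]12 | intermediate
12 | 1,4-dibromobutan-2-one | BrCCC(=O)CBr | starting material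
13 | 1-bromobut-3-en-2-one | C=CC(=O)CBr | intermediate
14 | (Z)-1-bromo-2-(triisopropylsilyloxy)buta-1,3-diene | Br/C=C(\O[Si](C(C)C)(C(C)C)C(C)C)C=C | intermediate
15 | 1-[(1R,5R)-5-bromo-4-(triisopropylsilyloxy)cyclohex-3-en-1-yl]-2-[(1R,2R,3S,6S)-6-methyl-3-(prop-1-en-2-yl)-7-oxabicyclo[4.1.0]heptan-2-yl]ethan-1-one | O=C(C[C@@H]1[C@@H](C(=C)C)CC[C@]2(C)O[C@H]12)[C@@H]1CC=C(O[Si](C(C)C)(C(C)C)C(C)C)[C@H](Br)C1 | intermediate
16 | (2R,4R)-2-bromo-4-{2-[(1R,2R,3S,6S)-6-methyl-3-(prop-1-en-2-yl)-7-oxabicyclo[4.1.0]heptan-2-yl]acetyl}cyclohexan-1-one | O=C(C[C@@H]1[C@@H](C(=C)C)CC[C@]2(C)O[C@H]12)[C@@H]1CCC(=O)[C@H](Br)C1 | intermediate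
17 | 1-[(1R,3R,4S)-3-bromo-4-hydroxy-4-methylcyclohexyl]-2-[(1R,2R,3S,6S)-6-methyl-3-(prop-1-en-2-yl)-7-oxabicyclo[4.1.0]heptan-2-yl]ethan-1-one | O=C(C[C@@H]1[C@@H](C(=C)C)CC[C@]2(C)O[C@H]12)[C@@H]1CC[C@](C)(O)[C@H](Br)C1 | intermediate
18 | (1S,2R,4R)-2-bromo-1-methyl-4-{3-[(1R,2R,3S,6S)-6-methyl-3-(prop-1-en-2-yl)-7-oxabicyclo[4.1.0]heptan-2-yl]prop-1-en-2-yl}cyclohexan-1-ol | C=C(C[C@@H]1[C@@H](C(=C)C)CC[C@]2(C)O[C@H]12)[C@@H]1CC[C@](C)(O)[C@H](Br)C1 | target

Total step count: 12. Longest linear sequence: 11 steps (steps 1–8 and 10–12, from (S)-carvone); step 9 is a one-step side branch.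

Steps most likely to fail

Step 10 (key step). What may go wrong: acid-induced opening or rearrangement of the trisubstituted oxirane, sluggish cycloaddition of the bromine-deactivated diene (with protodesilylation of the diene winning), or weak facial control by the catalyst. Fallback, setting out from 11 and coming back at 17 (it also removes the dependence on diene 14): enone 11 is heated with commercial 2-(trimethylsilyloxy)buta-1,3-diene (toluene, 90 °C, BHT; uncatalysed Diels–Alder reaction, no acid present) to give the trimethylsilyl enol ether cycloadduct F1 as both epimers at the acyl-bearing ring-B carbon. K2CO3 in MeOH cleaves the enol ether to the 4-acylcyclohexanone F2, in which that carbon is no longer stereogenic. Enamine-catalysed enantioselective alpha-bromination of the cyclohexanone (trans-4,5-diphenylimidazolidine as whichever enantiomer delivers the drawn configuration, benzoic acid, 4,4-dibromo-2,6-di-tert-butylcyclohexa-2,5-dienone, −30 °C) desymmetrises ring B and should give the (2R)-bromo diketone F3. MeTi(OiPr)3 then adds trans to bromine to give the cis-bromohydrin ketone F4 as a mixture at the acyl-bearing carbon, and DBU (toluene, 50 °C) equilibrates that ketone alpha-carbon to the all-equatorial isomer, which is 17.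

Step 11. What may go wrong: competing addition to the side-chain ketone, enolisation and epimerisation of the alpha-bromo ketone, or partial axial attack at C1. Fallback, setting out from 15 and coming back at 18: the cycloadduct 15 is isolated (Et3N quench, filtration through basic alumina) instead of being desilylated in the flask. Cp2TiMe2 (toluene, 65 °C) methylenates its only ketone to give the silyl enol ether diene F5; Bu4NF/AcOH (THF, −40 → 0 °C) unmasks the alpha-bromo ketone F6, now the only carbonyl group; MeMgBr/CeCl3 (THF, −78 °C) adds equatorially to give 18.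

Step 12. What may go wrong: consumption or complexation of the titanium reagent by the free tertiary hydroxyl, thermal semipinacol ring contraction of the metal alkoxide of the cis-bromohydrin, or no reaction at the hindered ketone. Fallback, setting out from 17 and coming back at 18: N-(trimethylsilyl)imidazole (CH2Cl2, rt) caps the tertiary alcohol as the trimethylsilyl ether F7. Wittig methylenation (Ph3P=CH2 from Ph3PCH3Br and KN(SiMe3)2, THF, 0 °C → rt) gives the silyl ether F8, and K2CO3/MeOH removes the silyl group to give 18.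

Further compounds
F1 | step 10 | 2-[(1R,2R,3S,6S)-6-methyl-3-(prop-1-en-2-yl)-7-oxabicyclo[4.1.0]heptan-2-yl]-1-[4-(trimethylsilyloxy)cyclohex-3-en-1-yl]ethan-1-one (both ring-B epimers) | C[Si](C)(C)OC1=CCC(CC1)C(=O)C[C@@H]1[C@@H](C(=C)C)CC[C@]2(C)O[C@H]12
F2 | step 10 | 4-{2-[(1R,2R,3S,6S)-6-methyl-3-(prop-1-en-2-yl)-7-oxabicyclo[4.1.0]heptan-2-yl]acetyl}cyclohexan-1-one | O=C1CCC(CC1)C(=O)C[C@@H]1[C@@H](C(=C)C)CC[C@]2(C)O[C@H]12
F3 | step 10 | (2R)-2-bromo-4-{2-[(1R,2R,3S,6S)-6-methyl-3-(prop-1-en-2-yl)-7-oxabicyclo[4.1.0]heptan-2-yl]acetyl}cyclohexan-1-one (both C-4 epimers) | O=C(C[C@@H]1[C@@H](C(=C)C)CC[C@]2(C)O[C@H]12)C1CCC(=O)[C@H](Br)C1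
F4 | step 10 | 1-[(3R,4S)-3-bromo-4-hydroxy-4-methylcyclohexyl]-2-[(1R,2R,3S,6S)-6-methyl-3-(prop-1-en-2-yl)-7-oxabicyclo[4.1.0]heptan-2-yl]ethan-1-one (both C-1 epimers) | O=C(C[C@@H]1[C@@H](C(=C)C)CC[C@]2(C)O[C@H]12)C1CC[C@](C)(O)[C@H](Br)C1
F5 | step 11 | {[(4R,6R)-6-bromo-4-{3-[(1R,2R,3S,6S)-6-methyl-3-(prop-1-en-2-yl)-7-oxabicyclo[4.1.0]heptan-2-yl]prop-1-en-2-yl}cyclohex-1-en-1-yl]oxy}tri(propan-2-yl)silane | C=C(C[C@@H]1[C@@H](C(=C)C)CC[C@]2(C)O[C@H]12)[C@@H]1CC=C(O[Si](C(C)C)(C(C)C)C(C)C)[C@H](Br)C1
F6 | step 11 | (2R,4R)-2-bromo-4-{3-[(1R,2R,3S,6S)-6-methyl-3-(prop-1-en-2-yl)-7-oxabicyclo[4.1.0]heptan-2-yl]prop-1-en-2-yl}cyclohexan-1-one | C=C(C[C@@H]1[C@@H](C(=C)C)CC[C@]2(C)O[C@H]12)[C@@H]1CCC(=O)[C@H](Br)C1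
F7 | step 12 | 1-[(1R,3R,4S)-3-bromo-4-methyl-4-(trimethylsilyloxy)cyclohexyl]-2-[(1R,2R,3S,6S)-6-methyl-3-(prop-1-en-2-yl)-7-oxabicyclo[4.1.0]heptan-2-yl]ethan-1-one | O=C(C[C@@H]1[C@@H](C(=C)C)CC[C@]2(C)O[C@H]12)[C@@H]1CC[C@](C)(O[Si](C)(C)C)[C@H](Br)C1
F8 | step 12 | {[(1S,2R,4R)-2-bromo-1-methyl-4-{3-[(1R,2R,3S,6S)-6-methyl-3-(prop-1-en-2-yl)-7-oxabicyclo[4.1.0]heptan-2-yl]prop-1-en-2-yl}cyclohexyl]oxy}trimethylsilane | C=C(C[C@@H]1[C@@H](C(=C)C)CC[C@]2(C)O[C@H]12)[C@@H]1CC[C@](C)(O[Si](C)(C)C)[C@H](Br)C1
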